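**Retrosynthetic overview**

1. Target ⇐ acetylation and desilylation of a triol C4 silyl ether ⇐ a nortricyclanone keto ester that still carries ring A as a silyl enol ether. C11–OH comes from an equilibrating reduction, C4–O from Rubottom oxidation and epimerisation, C3–OH and CH2OH from hydride.
2. Key disconnection: the nortricyclanone ⇐ α′-enolate of a cis-hydrindenone plus a vinylsulfonium salt. A Michael / Michael / 3-exo-tet cascade closes the bridged five-membered ring and the cyclopropane in one operation.
3. Hydrindenone ⇐ α-methylation and dehydrogenation ⇐ enantioselective Diels–Alder of the mesityl oxide silyl dienol ether with methyl 3-oxocyclopentenecarboxylate. This sets C1 and brings in the CMe2 group and the C3 oxygen.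
4. Ring order: cyclopentenone ring (bought) → ring A (Diels–Alder) → bridged ring and cyclopropane together (key step).

Assumption: the given SMILES defines the absolute configuration. Labels used in names: C1 = quaternary C bearing CH2OAc, C2 = ring CH2, C3 = CH–OAc, C4 = CH–OH, C5 = CMe2, C6 = apex quaternary C, C7 = bridge CH2, C8 and C9 = cyclopropane CH, C10 = cyclopropane C–CH3, C11 = bridge CH–OAc; ring A = C1–C6.

**Route**

Step 1
Reactants: 1 mesityl oxide (4-methylpent-3-en-2-one)
Product: 3 2-(tert-butyldimethylsilyloxy)-4-methylpenta-1,3-diene, via lithium dienolate 2 (not isolated)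
Conditions: LDA, THF, −78 °C; TBSOTf, −78 → 0 °C
Reagents that add atoms: tert-butyldimethylsilyl triflate, CC(C)(C)[Si](C)(C)OS(=O)(=O)C(F)(F)F
Why: Kinetic deprotonation at the α′-methyl group gives the cross-conjugated dienolate, which is O-silylated (silyl enol ether formation); no stereocentre is formed.

Step 2
Reactants: 3 2-(tert-butyldimethylsilyloxy)-4-methylpenta-1,3-diene; 4 methyl 3-oxocyclopent-1-ene-1-carboxylate
Product: 5 methyl (3aR,7aR)-5-(tert-butyldimethylsilyloxy)-7,7-dimethyl-1-oxo-1,2,3,4,7,7a-hexahydro-3aH-indene-3a-carboxylate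
Conditions: 3 (2 equiv), (R)-o-tolyl-oxazaborolidine·AlBr3 (10 mol%), CH2Cl2, −40 °C
Reagents that add atoms: none
Why: Proposed new method: a Lewis-acid-promoted, stepwise (Mukaiyama–Michael then ring closure) Diels–Alder of this cis-methyl-hindered 2-silyloxydiene with substituted cycloalkenones is known with strong aluminium Lewis acids, and here an AlBr3-activated chiral oxazaborolidine (known for Diels–Alder reactions of 2-cyclopentenones) is proposed to supply the same acidity and shield one enone face; the ketone-bound acid makes C1 the electrophilic carbon, so the CH2 terminus bonds to C1 and the CMe2 terminus to C6, suprafacial addition gives the cis fusion, and the catalyst enantiomer (to be confirmed on the first run) sets C1.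

Step 3
Reactants: 5 methyl (3aR,7aR)-5-(tert-butyldimethylsilyloxy)-7,7-dimethyl-1-oxo-1,2,3,4,7,7a-hexahydro-3aH-indene-3a-carboxylate
Product: 7 methyl (3aR,7aR)-5-(tert-butyldimethylsilyloxy)-2,7,7-trimethyl-1-oxo-1,2,3,4,7,7a-hexahydro-3aH-indene-3a-carboxylate (both C10 epimers), via lithium enolate 6 (not isolated)
Conditions: LDA, THF, −78 °C; MeI, −78 → 0 °C
Reagents that add atoms: iodomethane, CI
Why: Kinetic enolate alkylation; LDA removes a proton from the unhindered C10 methylene and not the buried ring-fusion C6–H, and the new C10 centre is destroyed in step 4.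

Step 4
Reactants: 7 methyl (3aR,7aR)-5-(tert-butyldimethylsilyloxy)-2,7,7-trimethyl-1-oxo-1,2,3,4,7,7a-hexahydro-3aH-indene-3a-carboxylate
Product: 10 methyl (3aS,7aR)-5-(tert-butyldimethylsilyloxy)-2,7,7-trimethyl-1-oxo-1,4,7,7a-tetrahydro-3aH-indene-3a-carboxylate (C9=C10 enone; same spatial arrangement at C1 as in 5), via lithium enolate 8 (not isolated), via trimethylsilyl enol ether 9 (not isolated)
Conditions: LDA, TMSCl, THF, −78 °C; then Pd(OAc)2 (1.1 equiv), MeCN, 25 °C
Reagents that add atoms: none
Why: Saegusa–Ito dehydrogenation; only the C10–C9 side has a β-hydrogen (C1 and C5 are quaternary), so the 2-methylcyclopentenone is the only possible enone.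

Step 5
Reactants: 10 methyl (3aS,7aR)-5-(tert-butyldimethylsilyloxy)-2,7,7-trimethyl-1-oxo-1,4,7,7a-tetrahydro-3aH-indene-3a-carboxylate
Product: 14 nortricyclanone keto ester (C11 ketone; C1 CO2Me syn to C7; ring A with C3=C4 TBS enol ether syn to C11), via lithium dienolate 11 (not isolated), via sulfonium ylide 12 (not isolated), via sulfonium enolate 13 (not isolated)
Conditions: LDA, THF, −78 → −40 °C; CH2=CH–SPh2+ TfO− (1.2 equiv), −78 → 40 °C
Reagents that add atoms: diphenylvinylsulfonium triflate, C=C[S+](c1ccccc1)c1ccccc1.[O-]S(=O)(=O)C(F)(F)F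
Why: Proposed new method: the α′-enolate (C6 carries the only acidic proton) adds to the vinylsulfonium salt, the resulting sulfur ylide adds intramolecularly to C9 of the enone to close the bicyclo[2.2.1] ring, and the C10 enolate then displaces diphenyl sulfide at C8 (3-exo-tet) to close the cyclopropane, so two rings and three C–C bonds form in one flask; the closest known reactions are the bicycloannulation of cycloalkenone α′-enolates with vinylphosphonium salts or nitro-olefins, the Michael–Michael–SN2 sequence with α-bromoacrylates, and enone cyclopropanation by vinylsulfonium-derived ylides; C6 is set by attack on the enolate face cis to the angular ester (cis-hydrindanone-type alkylation, the main uncertainty), and C8, C9 and C10 then follow from the geometry of bridging.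

Step 6
Reactants: 14 nortricyclanone keto ester
Product: 15 C11 alcohol (OH in the open gap beside C7; H under ring A)
Conditions: Shvo catalyst (3 mol%), i-PrOH–toluene, 90 °C
Reagents that add atoms: none
Why: Ruthenium-catalysed transfer hydrogenation (Meerwein–Ponndorf-type) is reversible, so the carbinol equilibrates through the ketone to the more stable C11 epimer with OH away from ring A, whereas kinetic hydride from the open face would give the other epimer.

Step 7
Reactants: 15 C11 alcohol
Product: 17 C3 ketone with axial C4–OTBS (C4–O cis to C11), via silyloxy epoxide 16 (not isolated)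
Conditions: mCPBA, NaHCO3, CH2Cl2, −20 → 0 °C
Reagents that add atoms: meta-chloroperoxybenzoic acid, OOC(=O)c1cccc(Cl)c1
Why: Rubottom oxidation; the peracid epoxidises the silyl enol ether on the face away from the pseudoaxial C5 methyl and the C1 ester, and the silyloxy epoxide opens with 1,4-silyl shift to the α-silyloxy ketone, giving the axial C4–O that step 8 corrects.

Step 8
Reactants: 17 C3 ketone with axial C4–OTBS
Product: 18 C3 ketone with equatorial C4–OTBS (target C4 configuration)
Conditions: DBU (0.3 equiv), toluene, 60 °C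
Reagents that add atoms: none
Why: Base-mediated epimerisation through the C3 enolate moves the silyloxy group from the axial position (1,3-diaxial to C11) to the equatorial one under thermodynamic control.

Step 9
Reactants: 18 C3 ketone with equatorial C4–OTBS
Product: 19 triol C4 TBS ether (C1 CH2OH; axial C3–OH; C11–OH)
Conditions: DIBAL-H (6 equiv), CH2Cl2, −78 → 0 °C; Rochelle salt
Reagents that add atoms: none
Why: Hydride reduction; the ester gives the hydroxymethyl group, and the C3 ketone is attacked from the face opposite the syn-axial C1 and C5 substituents (steric approach control), giving the axial C3 alcohol cis to the C4 silyl ether.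

Step 10
Reactants: 19 triol C4 TBS ether
Product: 20 triacetate C4 TBS ether
Conditions: Ac2O, Et3N, DMAP (cat.), CH2Cl2, 25–40 °C
Reagents that add atoms: acetic anhydride, CC(=O)OC(C)=O
Why: DMAP-catalysed acetylation esterifies the primary, C3 and C11 hydroxyl groups while C4 stays blocked as its silyl ether, which fixes the acetate pattern; no stereocentre changes.

Step 11
Reactants: 20 triacetate C4 TBS ether
Product: 21 target CNP0197219.1
Conditions: HF·pyridine, THF, 0 → 25 °C
Reagents that add atoms: none
Why: Fluoride desilylation under weakly acidic conditions frees the hindered C4 hydroxyl group without base-induced 3→4 acetyl migration; no stereocentre changes.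

**Compound list**

1 | mesityl oxide (4-methylpent-3-en-2-one) | CC(=O)C=C(C)C | starting material
2 | lithium 4-methylpenta-1,3-dien-2-olate | [Li+].[O-]C(=C)C=C(C)C | intermediate
3 | 2-(tert-butyldimethylsilyloxy)-4-methylpenta-1,3-diene | C=C(O[Si](C)(C)C(C)(C)C)C=C(C)C | intermediate
4 | methyl 3-oxocyclopent-1-ene-1-carboxylate | COC(=O)C1=CC(=O)CC1 | starting material
5 | methyl (3aR,7aR)-5-(tert-butyldimethylsilyloxy)-7,7-dimethyl-1-oxo-1,2,3,4,7,7a-hexahydro-3aH-indene-3a-carboxylate (cis-fused) | COC(=O)[C@]12CC(O[Si](C)(C)C(C)(C)C)=CC(C)(C)[C@H]1C(=O)CC2 | intermediate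
6 | lithium enolate of 5 (C10=C11–OLi) | COC(=O)[C@]12CC(O[Si](C)(C)C(C)(C)C)=CC(C)(C)[C@H]1C([O-])=CC2.[Li+] | intermediate
7 | 2-methyl ketone: methyl (3aR,7aR)-5-(tert-butyldimethylsilyloxy)-2,7,7-trimethyl-1-oxo-1,2,3,4,7,7a-hexahydro-3aH-indene-3a-carboxylate (C10 epimers) | COC(=O)[C@]12CC(O[Si](C)(C)C(C)(C)C)=CC(C)(C)[C@H]1C(=O)C(C)C2 | intermediate
8 | lithium enolate of 7 (C10=C11–OLi) | COC(=O)[C@]12CC(O[Si](C)(C)C(C)(C)C)=CC(C)(C)[C@H]1C([O-])=C(C)C2.[Li+] | intermediate
9 | trimethylsilyl enol ether of 7 | COC(=O)[C@]12CC(O[Si](C)(C)C(C)(C)C)=CC(C)(C)[C@H]1C(O[Si](C)(C)C)=C(C)C2 | intermediate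
10 | enone: methyl (3aS,7aR)-5-(tert-butyldimethylsilyloxy)-2,7,7-trimethyl-1-oxo-1,4,7,7a-tetrahydro-3aH-indene-3a-carboxylate (cis-fused; C1 arranged as in 5) | COC(=O)[C@]12CC(O[Si](C)(C)C(C)(C)C)=CC(C)(C)[C@H]1C(=O)C(C)=C2 | intermediate
11 | lithium cross-conjugated dienolate of 10 (C6=C11–OLi; C9=C10) | COC(=O)[C@]12CC(O[Si](C)(C)C(C)(C)C)=CC(C)(C)C1=C([O-])C(C)=C2.[Li+] | intermediate
12 | sulfonium ylide: C6 carries CH2–CH(−)–S(+)Ph2 cis to the C1 ester; enone restored | COC(=O)[C@]12CC(O[Si](C)(C)C(C)(C)C)=CC(C)(C)[C@@]1(C[CH-][S+](c3ccccc3)c3ccccc3)C(=O)C(C)=C2 | intermediate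
13 | bicyclo[2.2.1] sulfonium enolate: exo-SPh2(+) on C8; enolate C10=C11–O(−) | COC(=O)[C@]12CC(O[Si](C)(C)C(C)(C)C)=CC(C)(C)[C@]13C[C@H]([S+](c4ccccc4)c4ccccc4)[C@H]2C(C)=C3[O-] | intermediate
14 | nortricyclanone keto ester (C11 ketone; C1 CO2Me syn to C7; ring A C3=C4 TBS enol ether syn to C11) | COC(=O)[C@]12CC(O[Si](C)(C)C(C)(C)C)=CC(C)(C)[C@]13C[C@@H]1[C@H]2[C@]1(C)C3=O | intermediate
15 | C11 alcohol (OH on the C7 side) | COC(=O)[C@]12CC(O[Si](C)(C)C(C)(C)C)=CC(C)(C)[C@]13C[C@@H]1[C@H]2[C@]1(C)[C@H]3O | intermediate
16 | C3/C4 silyloxy epoxide (epoxide oxygen on the C11 face) | COC(=O)[C@]12C[C@@]3(O[Si](C)(C)C(C)(C)C)O[C@H]3C(C)(C)[C@]14C[C@@H]1[C@H]2[C@]1(C)[C@H]4O | intermediate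
17 | C3 ketone with axial C4–OTBS (cis to C11) | COC(=O)[C@]12CC(=O)[C@@H](O[Si](C)(C)C(C)(C)C)C(C)(C)[C@]13C[C@@H]1[C@H]2[C@]1(C)[C@H]3O | intermediate
18 | C3 ketone with equatorial C4–OTBS (target C4 configuration) | COC(=O)[C@]12CC(=O)[C@H](O[Si](C)(C)C(C)(C)C)C(C)(C)[C@]13C[C@@H]1[C@H]2[C@]1(C)[C@H]3O | intermediate
19 | triol C4 TBS ether (CH2OH on C1; axial C3–OH; C11–OH) | OC[C@]12C[C@H](O)[C@H](O[Si](C)(C)C(C)(C)C)C(C)(C)[C@]13C[C@@H]1[C@H]2[C@]1(C)[C@H]3O | intermediate
20 | triacetate C4 TBS ether | CC(=O)OC[C@]12C[C@H](OC(C)=O)[C@H](O[Si](C)(C)C(C)(C)C)C(C)(C)[C@]13C[C@@H]1[C@H]2[C@]1(C)[C@H]3OC(C)=O | intermediate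
21 | target CNP0197219.1 | CC(=O)OC[C@]12C[C@H](OC(C)=O)[C@H](O)C(C)(C)[C@]13C[C@@H]1[C@H]2[C@]1(C)[C@H]3OC(C)=O | target

**Step count and risks**

Total step count: 11. Longest linear sequence: 11 steps (1 → 21; compound 4 is bought).

Steps most likely to fail:

- **Step 5 (key cascade).** Two things can go wrong. The ylide may be protonated or fail to close. More seriously, the electrophile may enter the enolate face anti to the ester, because the C5 gem-dimethyl group crowds the ester face; that would give the diastereomer with ring A beside C7. Fallback: change to a stepwise, reversible nitro-olefin bicycloannulation. It sets out from 10: the dienolate 11 is made with LDA as before and treated with nitroethylene at −78 → −20 °C. The nitronate formed adds back to C9, and quenching gives the isolable 8-exo-nitro bicyclo[2.2.1]heptanone F1. F1 is then heated with LiHMDS in THF–HMPA at 65 °C, where the C10 enolate displaces nitrite and the route is rejoined at 14. Both conjugate additions are reversible here, so the diastereomers can funnel through the less strained closure, in which ring A lies beside the flat C11 carbonyl.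

- **Step 2 (enantioselective hindered Diels–Alder).** The chiral Lewis acid may give only the open-chain Mukaiyama–Michael product or low ee. Fallback: resolution instead of asymmetric catalysis. It sets out from 3 and 4, which are combined under the achiral mixed Lewis acid AlBr3/AlMe3 in toluene–CH2Cl2 at −5 °C. This gives racemic material, that is 5 together with its (3aS,7aS) enantiomer F2. F2 is removed by preparative chiral SFC, and the route is rejoined at 5.

- **Step 6 (equilibrating reduction at C11).** The hindered ketone may be reduced too slowly, or the equilibrium may not be clean. Fallback: invert the kinetic alcohol through the cyclopropylcarbinyl cation. It sets out from 14, which NaBH4 in MeOH at 0 °C reduces from the open face to the C11-epimeric alcohol F3. F3 is acylated with trifluoroacetic anhydride and pyridine to the C11 trifluoroacetate F4. Solvolysis of F4 in aqueous acetone buffered with 2,6-lutidine ionises it to the nortricyclyl cation, which takes up water on the open face beside C7, and the route is rejoined at 15.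

**Further compounds**

F1 | step 5 | 8-exo-nitro bicyclo[2.2.1]heptanone double-Michael adduct of 10 (NO2 on C8; C11 ketone; C10 H/CH3 epimers) | COC(=O)[C@]12CC(O[Si](C)(C)C(C)(C)C)=CC(C)(C)[C@]13C[C@H]([N+](=O)[O-])[C@H]2C(C)C3=O
F2 | step 2 | methyl (3aS,7aS)-5-(tert-butyldimethylsilyloxy)-7,7-dimethyl-1-oxo-1,2,3,4,7,7a-hexahydro-3aH-indene-3a-carboxylate (enantiomer of 5) | COC(=O)[C@@]12CC(O[Si](C)(C)C(C)(C)C)=CC(C)(C)[C@@H]1C(=O)CC2
F3 | step 6 | C11 epimer of 15 (OH under ring A) | COC(=O)[C@]12CC(O[Si](C)(C)C(C)(C)C)=CC(C)(C)[C@]13C[C@@H]1[C@H]2[C@]1(C)[C@@H]3O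
F4 | step 6 | C11 trifluoroacetate of F3 | COC(=O)[C@]12CC(O[Si](C)(C)C(C)(C)C)=CC(C)(C)[C@]13C[C@@H]1[C@H]2[C@]1(C)[C@@H]3OC(=O)C(F)(F)F
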